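**Plan**

- Retrosynthesis: the C27 chain is cut at C11'=C12' (two-carbon amide phosphonate), at C11=C12 (C15 ylide plus the C10 dialdehyde) and at C7=C8 (C5 phosphonate plus a C10 ring aldehyde). The C5 and C6 carbinols are traced back through a triol to an oxirane on β-cyclogeraniol.
- Enabling feature: in the ring (C1 to C6) the trans C5–C6 diol is what anti addition of two oxygens to a tetrasubstituted C5=C6 alkene leaves, and C6 carries the one-carbon arm C7, which as a hydroxymethyl group is an allylic anchor for titanium.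
- Forward: the cyclohexane is bought; the only ring made is the oxirane (step 2), which water opens at C5 (step 3). The chain then grows outward: C7=C8, C11=C12, C11'=C12'.
- Stereochemistry: C5 and C6 are both set by the tartrate in the epoxidation (C6–O kept, C5 inverted on hydrolysis). The E alkenes come from stabilised-phosphonate olefinations, a Wittig step with iodine equilibration, and the geometry already present in the C5 and C10 building blocks.

Key step: step 2

Remark: carotenoid numbering is used (ring C1–C6, chain C7–C15 then C15'–C10'); phosphonate 7 is taken as its E isomer, minor Z-alkene isomers are assumed separable by chromatography, and polyenes are handled in dim light.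

**Route**

Step 1
Reactants: 1 β-cyclocitral
Product: 2 β-cyclogeraniol, (2,6,6-trimethylcyclohex-1-en-1-yl)methanol
Conditions: NaBH4, MeOH, 0 °C
Reagents that add atoms: none
Why: Borohydride 1,2-reduction of the conjugated aldehyde, in which the fully substituted β-carbon C5 resists conjugate hydride addition, so the tetrasubstituted C5=C6 alkene survives as the allylic alcohol needed for the epoxidation.

Step 2
Reactants: 2 β-cyclogeraniol
Product: 3 [(1S,6S)-2,2,6-trimethyl-7-oxabicyclo[4.1.0]heptan-1-yl]methanol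
Conditions: Ti(OiPr)4 (10 mol %), L-(+)-diethyl tartrate (14 mol %), tBuOOH (2 equiv, anhydrous in isooctane), 4 Å molecular sieves, CH2Cl2, −25 °C
Reagents that add atoms: tert-butyl hydroperoxide, CC(C)(C)OO
Why: Katsuki–Sharpless asymmetric epoxidation of a primary allylic alcohol: the C7 alkoxide of 2 and the hydroperoxide both exchange onto the tartrate-bridged titanium dimer, and the distal peroxide oxygen is passed to the C5=C6 π bond inside that assembly. The oxirane, the only ring formed, closes by one concerted oxygen-atom transfer ([2+1] addition) that makes the C5–O and C6–O bonds on the same face, so it is necessarily cis-fused to the six-membered ring. Both new stereocentres are reagent-controlled: 2 is geraniol with its C2 hydrogen replaced and its alkene termini tied into a ring, so the L-(+) tartrate that turns geraniol into the (2S,3S)-epoxide should place oxygen on the corresponding face and give the (1S,6S) oxirane. The step needs only enantioface selectivity, which the substrate secures through its single anchoring group, the allylic C7 hydroxyl, while the electron-rich tetrasubstituted alkene keeps the rate acceptable. Catalytic titanium with sieves is preferred because it limits alkoxide opening of the 2,2-disubstituted epoxy alcohol.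

Step 3
Reactants: 3 [(1S,6S)-2,2,6-trimethyl-7-oxabicyclo[4.1.0]heptan-1-yl]methanol
Product: 4 (1S,2R)-1-(hydroxymethyl)-2,6,6-trimethylcyclohexane-1,2-diol
Conditions: HClO4 (5 mol %, aqueous), THF–H2O (3:1), 0 °C → rt
Reagents that add atoms: water, O
Why: Acid-catalysed hydrolysis of a 2,3-epoxy alcohol at the carbon remote from the hydroxymethyl group: water attacks the protonated oxirane at C5 from the face opposite the leaving oxygen (inversion at C5), because C6 is deactivated inductively by C7–OH and shielded by the quaternary C1, while the C6–O bond and its configuration are untouched, which gives the trans diol.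

Step 4
Reactants: 4 (1S,2R)-1-(hydroxymethyl)-2,6,6-trimethylcyclohexane-1,2-diol
Product: 5 trimethyl-[[(1S,2R)-2,6,6-trimethyl-1,2-bis(trimethylsilyloxy)cyclohexyl]methoxy]silane
Conditions: Me3SiOTf (3.6 equiv), 2,6-lutidine (5 equiv), CH2Cl2, −78 → 0 °C
Reagents that add atoms: trimethylsilyl trifluoromethanesulfonate, C[Si](C)(C)OS(=O)(=O)C(F)(F)F
Why: Silylation with a silyl triflate and a hindered pyridine base, the small trimethylsilyl group being chosen because it still reaches the congested tertiary C6 hydroxyl; capping both tertiary alcohols shuts off retro-aldol cleavage of C5–C6 and α-ketol ring expansion once C7 is an aldehyde, and no stereocentre is touched.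

Step 5
Reactants: 5 trimethyl-[[(1S,2R)-2,6,6-trimethyl-1,2-bis(trimethylsilyloxy)cyclohexyl]methoxy]silane
Product: 6 (1R,2R)-2,6,6-trimethyl-1,2-bis(trimethylsilyloxy)cyclohexane-1-carbaldehyde
Conditions: (COCl)2, DMSO, CH2Cl2, −78 → −30 °C; Et3N, −78 → 0 °C
Reagents that add atoms: none
Why: Swern oxidation carried out directly on a primary trimethylsilyl ether, a known selective oxidative desilylation: chlorodimethylsulfonium chloride exchanges only at the unhindered primary oxygen and base then gives the aldehyde, whereas the tertiary silyl ethers cannot form an oxidisable alkoxysulfonium salt and the quaternary α-carbon cannot epimerise.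

Step 6
Reactants: 6 (1R,2R)-2,6,6-trimethyl-1,2-bis(trimethylsilyloxy)cyclohexane-1-carbaldehyde; 7 triethyl 3-methyl-4-phosphonocrotonate
Product: 9 ethyl (2E,4E)-3-methyl-5-[(1R,2R)-2,6,6-trimethyl-1,2-bis(trimethylsilyloxy)cyclohexyl]penta-2,4-dienoate, via lithiated phosphonate 8 (not isolated)
Conditions: 7, LiN(SiMe3)2, THF, −78 °C; then 6, −78 °C → rt
Reagents that add atoms: none
Why: Horner–Wadsworth–Emmons olefination with the vinylogous phosphonate carbanion, which should form C7=C8 with E geometry through reversible addition and elimination from the less crowded adduct, while the C9=C10 geometry is carried in from 7 and any 9Z isomer is removed by chromatography.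

Step 7
Reactants: 9 ethyl (2E,4E)-3-methyl-5-[(1R,2R)-2,6,6-trimethyl-1,2-bis(trimethylsilyloxy)cyclohexyl]penta-2,4-dienoate
Product: 10 (2E,4E)-3-methyl-5-[(1R,2R)-2,6,6-trimethyl-1,2-bis(trimethylsilyloxy)cyclohexyl]penta-2,4-dien-1-ol
Conditions: iBu2AlH (2.5 equiv), CH2Cl2, −78 °C; aqueous potassium sodium tartrate
Reagents that add atoms: none
Why: Reduction of the dienoate with iBu2AlH, a 1,2-hydride reduction that stops at the allylic alcohol and leaves the diene and the tertiary silyl ethers alone at low temperature.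

Step 8
Reactants: 10 (2E,4E)-3-methyl-5-[(1R,2R)-2,6,6-trimethyl-1,2-bis(trimethylsilyloxy)cyclohexyl]penta-2,4-dien-1-ol
Product: 12 [(2E,4E)-3-methyl-5-[(1R,2R)-2,6,6-trimethyl-1,2-bis(trimethylsilyloxy)cyclohexyl]penta-2,4-dien-1-yl]triphenylphosphonium bromide, via allylic bromide 11 (not isolated)
Conditions: CBr4 (1.1 equiv), PPh3 (1.1 equiv), 2,6-lutidine (0.2 equiv), CH2Cl2, −20 → 0 °C; then PPh3 (1.2 equiv), rt; precipitation with Et2O
Reagents that add atoms: carbon tetrabromide, BrC(Br)(Br)Br; triphenylphosphine, c1ccccc1P(c1ccccc1)c1ccccc1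
Why: Appel bromination of the primary allylic alcohol under near-neutral conditions followed in the same flask by SN2 quaternisation of triphenylphosphine, which avoids isolating the labile dienyl bromide and avoids acidic PPh3·HBr conditions that could ionise the tertiary allylic C6 oxygen.

Step 9
Reactants: 12 [(2E,4E)-3-methyl-5-[(1R,2R)-2,6,6-trimethyl-1,2-bis(trimethylsilyloxy)cyclohexyl]penta-2,4-dien-1-yl]triphenylphosphonium bromide; 13 (2E,4E,6E)-2,7-dimethylocta-2,4,6-trienedial
Product: 15 (2E,4E,6E,8E,10E,12E)-2,7,11-trimethyl-13-[(1R,2R)-2,6,6-trimethyl-1,2-bis(trimethylsilyloxy)cyclohexyl]trideca-2,4,6,8,10,12-hexaenal, via phosphorus ylide 14 (not isolated)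
Conditions: 12, NaN(SiMe3)2, THF, −78 °C; cannulated into 13 (3 equiv), THF, −78 → 0 °C; then I2 (1 mol %), CH2Cl2, rt, diffuse light
Reagents that add atoms: none
Why: Wittig olefination of the semi-stabilised allylic ylide with the symmetrical dialdehyde in excess so that only one formyl group reacts; the new C11=C12 bond should form as an E/Z mixture, and iodine-catalysed equilibration is expected to convert the strained 11Z isomer into the all-E polyene.

Step 10
Reactants: 15 (2E,4E,6E,8E,10E,12E)-2,7,11-trimethyl-13-[(1R,2R)-2,6,6-trimethyl-1,2-bis(trimethylsilyloxy)cyclohexyl]trideca-2,4,6,8,10,12-hexaenal; 16 diethyl [2-(methoxy(methyl)amino)-2-oxoethyl]phosphonate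
Product: 18 (2E,4E,6E,8E,10E,12E,14E)-N-methoxy-N,4,9,13-tetramethyl-15-[(1R,2R)-2,6,6-trimethyl-1,2-bis(trimethylsilyloxy)cyclohexyl]pentadeca-2,4,6,8,10,12,14-heptaenamide, via sodium phosphonate 17 (not isolated)
Conditions: 16, NaH, THF, 0 °C; then 15, 0 °C → rt
Reagents that add atoms: none
Why: Horner–Wadsworth–Emmons olefination with a stabilised amide phosphonate, which is E-selective for the new C11'=C12' bond and adds the last two carbons at the amide oxidation level, so the chain cannot be homologated twice.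

Step 11
Reactants: 18 (2E,4E,6E,8E,10E,12E,14E)-N-methoxy-N,4,9,13-tetramethyl-15-[(1R,2R)-2,6,6-trimethyl-1,2-bis(trimethylsilyloxy)cyclohexyl]pentadeca-2,4,6,8,10,12,14-heptaenamide
Product: 19 (2E,4E,6E,8E,10E,12E,14E)-4,9,13-trimethyl-15-[(1R,2R)-2,6,6-trimethyl-1,2-bis(trimethylsilyloxy)cyclohexyl]pentadeca-2,4,6,8,10,12,14-heptaenal
Conditions: iBu2AlH (1.5 equiv), THF, −78 °C; aqueous potassium sodium tartrate
Reagents that add atoms: none
Why: Reduction of a Weinreb amide with iBu2AlH to the aldehyde, the chelated tetrahedral aluminium adduct persisting until hydrolysis so that over-reduction to the alcohol is not expected.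

Step 12
Reactants: 19 (2E,4E,6E,8E,10E,12E,14E)-4,9,13-trimethyl-15-[(1R,2R)-2,6,6-trimethyl-1,2-bis(trimethylsilyloxy)cyclohexyl]pentadeca-2,4,6,8,10,12,14-heptaenal
Product: 20 (2E,4E,6E,8E,10E,12E,14E)-15-[(1R,2R)-1,2-dihydroxy-2,6,6-trimethylcyclohexyl]-4,9,13-trimethylpentadeca-2,4,6,8,10,12,14-heptaenal
Conditions: Bu4NF (2.5 equiv), AcOH (2.5 equiv), THF, 0 °C → rt, dim light
Reagents that add atoms: none
Why: Fluoride-induced cleavage of the two tertiary trimethylsilyl ethers, buffered with acetic acid so that neither base-promoted degradation of the polyenal nor acid-promoted ionisation of the tertiary allylic C6–OH intervenes, which leaves both carbinol configurations as set in steps 2 and 3.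

**Compound list**

1 | β-cyclocitral (2,6,6-trimethylcyclohex-1-ene-1-carbaldehyde) | CC1=C(C=O)C(C)(C)CCC1 | starting material
2 | β-cyclogeraniol, (2,6,6-trimethylcyclohex-1-en-1-yl)methanol | CC1=C(CO)C(C)(C)CCC1 | intermediate
3 | [(1S,6S)-2,2,6-trimethyl-7-oxabicyclo[4.1.0]heptan-1-yl]methanol | OC[C@@]1(O2)C(C)(C)CCC[C@@]12C | intermediate
4 | (1S,2R)-1-(hydroxymethyl)-2,6,6-trimethylcyclohexane-1,2-diol | OC[C@@]1(O)C(C)(C)CCC[C@@]1(C)O | intermediate
5 | trimethyl-[[(1S,2R)-2,6,6-trimethyl-1,2-bis(trimethylsilyloxy)cyclohexyl]methoxy]silane | C[Si](C)(C)OC[C@@]1(O[Si](C)(C)C)C(C)(C)CCC[C@@]1(C)O[Si](C)(C)C | intermediate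
6 | (1R,2R)-2,6,6-trimethyl-1,2-bis(trimethylsilyloxy)cyclohexane-1-carbaldehyde | O=C[C@@]1(O[Si](C)(C)C)C(C)(C)CCC[C@@]1(C)O[Si](C)(C)C | intermediate
7 | triethyl 3-methyl-4-phosphonocrotonate, ethyl (2E)-4-(diethoxyphosphoryl)-3-methylbut-2-enoate | CCOC(=O)/C=C(C)/CP(=O)(OCC)OCC | starting material
8 | lithium salt of 7 deprotonated at C4 | [Li+].CCOC(=O)/C=C(C)/[CH-]P(=O)(OCC)OCC | intermediate
9 | ethyl (2E,4E)-3-methyl-5-[(1R,2R)-2,6,6-trimethyl-1,2-bis(trimethylsilyloxy)cyclohexyl]penta-2,4-dienoate | CCOC(=O)/C=C(C)/C=C/[C@@]1(O[Si](C)(C)C)C(C)(C)CCC[C@@]1(C)O[Si](C)(C)C | intermediate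
10 | (2E,4E)-3-methyl-5-[(1R,2R)-2,6,6-trimethyl-1,2-bis(trimethylsilyloxy)cyclohexyl]penta-2,4-dien-1-ol | OC/C=C(C)/C=C/[C@@]1(O[Si](C)(C)C)C(C)(C)CCC[C@@]1(C)O[Si](C)(C)C | intermediate
11 | (1R,2R)-1-[(1E,3E)-5-bromo-3-methylpenta-1,3-dien-1-yl]-2,6,6-trimethyl-1,2-bis(trimethylsilyloxy)cyclohexane | BrC/C=C(C)/C=C/[C@@]1(O[Si](C)(C)C)C(C)(C)CCC[C@@]1(C)O[Si](C)(C)C | intermediate
12 | [(2E,4E)-3-methyl-5-[(1R,2R)-2,6,6-trimethyl-1,2-bis(trimethylsilyloxy)cyclohexyl]penta-2,4-dien-1-yl]triphenylphosphonium bromide | [Br-].c1ccccc1[P+](c1ccccc1)(c1ccccc1)C/C=C(C)/C=C/[C@@]1(O[Si](C)(C)C)C(C)(C)CCC[C@@]1(C)O[Si](C)(C)C | intermediate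
13 | (2E,4E,6E)-2,7-dimethylocta-2,4,6-trienedial | O=C/C(C)=C/C=C/C=C(C)/C=O | starting material
14 | [(2E,4E)-3-methyl-5-[(1R,2R)-2,6,6-trimethyl-1,2-bis(trimethylsilyloxy)cyclohexyl]penta-2,4-dien-1-ylidene]triphenylphosphorane | c1ccccc1P(c1ccccc1)(c1ccccc1)=C/C=C(C)/C=C/[C@@]1(O[Si](C)(C)C)C(C)(C)CCC[C@@]1(C)O[Si](C)(C)C | intermediate
15 | (2E,4E,6E,8E,10E,12E)-2,7,11-trimethyl-13-[(1R,2R)-2,6,6-trimethyl-1,2-bis(trimethylsilyloxy)cyclohexyl]trideca-2,4,6,8,10,12-hexaenal | O=C/C(C)=C/C=C/C=C(C)/C=C/C=C(C)/C=C/[C@@]1(O[Si](C)(C)C)C(C)(C)CCC[C@@]1(C)O[Si](C)(C)C | intermediate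
16 | diethyl [2-(methoxy(methyl)amino)-2-oxoethyl]phosphonate | CCOP(=O)(CC(=O)N(C)OC)OCC | starting material
17 | sodium salt of 16 deprotonated at the methylene carbon | [Na+].CCOP(=O)([CH-]C(=O)N(C)OC)OCC | intermediate
18 | (2E,4E,6E,8E,10E,12E,14E)-N-methoxy-N,4,9,13-tetramethyl-15-[(1R,2R)-2,6,6-trimethyl-1,2-bis(trimethylsilyloxy)cyclohexyl]pentadeca-2,4,6,8,10,12,14-heptaenamide | CON(C)C(=O)/C=C/C(C)=C/C=C/C=C(C)/C=C/C=C(C)/C=C/[C@@]1(O[Si](C)(C)C)C(C)(C)CCC[C@@]1(C)O[Si](C)(C)C | intermediate
19 | (2E,4E,6E,8E,10E,12E,14E)-4,9,13-trimethyl-15-[(1R,2R)-2,6,6-trimethyl-1,2-bis(trimethylsilyloxy)cyclohexyl]pentadeca-2,4,6,8,10,12,14-heptaenal | O=C/C=C/C(C)=C/C=C/C=C(C)/C=C/C=C(C)/C=C/[C@@]1(O[Si](C)(C)C)C(C)(C)CCC[C@@]1(C)O[Si](C)(C)C | intermediate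
20 | (2E,4E,6E,8E,10E,12E,14E)-15-[(1R,2R)-1,2-dihydroxy-2,6,6-trimethylcyclohexyl]-4,9,13-trimethylpentadeca-2,4,6,8,10,12,14-heptaenal, (5R,6R)-5,6-dihydroxy-5,6-dihydro-10'-apo-β-caroten-10'-al | CC(/C=C/C=O)=C\C=C\C=C(C)\C=C\C=C(C)\C=C\[C@@]1(O)C(C)(C)CCC[C@@]1(C)O | target

**Count and risks**

Total step count: 12. Longest linear sequence: 12 steps (1 to 20); compounds 7, 13 and 16 are bought.

Step 2. The enantioface discrimination may be eroded because the tetrasubstituted alkene sits next to a quaternary carbon, so turnover inside the chiral titanium complex may be slow and a less selective background oxidation may compete. The fallback sets out from 2 and gives up reagent control in favour of resolution. Hydroxyl-directed epoxidation with VO(acac)2 and tBuOOH in toluene would give the racemic, necessarily cis-fused epoxy alcohol F1. Acylation with (1S)-camphanic chloride (Et3N, DMAP, CH2Cl2) would give the diastereomeric esters, the (1S,6S)-epoxide camphanate F2 and the (1R,6R)-epoxide camphanate F3, to be separated by crystallisation or chromatography. Methanolysis of F2 (K2CO3, MeOH, 0 °C) returns to the route at 3.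

Step 3. The protonated oxirane may ionise fully at C5, which would lose the anti stereospecificity, or it may be opened at C6, which leads to the enantiomeric diol; elimination to allylic alcohols or ring contraction may also compete. The fallback sets out from 3 and replaces protic hydrolysis by a chelation-directed opening: Ti(OiPr)4 with benzoic acid in CH2Cl2 binds the C7 alkoxide and the oxirane oxygen and should deliver the carboxylate to C5 with inversion under aprotic conditions. This gives (1R,2S)-2-hydroxy-2-(hydroxymethyl)-1,3,3-trimethylcyclohexyl benzoate F4, and methanolysis (K2CO3, MeOH) comes back to the route at 4.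

Step 6. Addition of the branched phosphonate carbanion to an aldehyde flanked by two fully substituted carbons may be slow, and the allylic anion may scramble the C9=C10 geometry. The fallback sets out from 6 and swaps carbonyl olefination with a C5 anion for a one-carbon olefination plus cross-coupling. Takai iodo-olefination (CrCl2, CHI3, THF, 0 °C → rt, divalent chromium) should give (1R,2R)-1-[(E)-2-iodoethenyl]-2,6,6-trimethyl-1,2-bis(trimethylsilyloxy)cyclohexane F5. Stille coupling of F5 with ethyl (E)-3-(tributylstannyl)but-2-enoate (PdCl2(MeCN)2, DMF, rt) forms the C8–C9 bond with both alkene geometries preset and comes back to the route at 9.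

**Further compounds**

F1 | step 2 | racemic [(1RS,6RS)-2,2,6-trimethyl-7-oxabicyclo[4.1.0]heptan-1-yl]methanol | OCC1(O2)C(C)(C)CCCC12C
F2 | step 2 | [(1S,6S)-2,2,6-trimethyl-7-oxabicyclo[4.1.0]heptan-1-yl]methyl (1S,4R)-4,7,7-trimethyl-3-oxo-2-oxabicyclo[2.2.1]heptane-1-carboxylate | O=C(OC[C@@]1(O2)C(C)(C)CCC[C@@]12C)[C@@]12CC[C@@](C)(C(=O)O1)C2(C)C
F3 | step 2 | [(1R,6R)-2,2,6-trimethyl-7-oxabicyclo[4.1.0]heptan-1-yl]methyl (1S,4R)-4,7,7-trimethyl-3-oxo-2-oxabicyclo[2.2.1]heptane-1-carboxylate | O=C(OC[C@]1(O2)C(C)(C)CCC[C@]12C)[C@@]12CC[C@@](C)(C(=O)O1)C2(C)C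
F4 | step 3 | (1R,2S)-2-hydroxy-2-(hydroxymethyl)-1,3,3-trimethylcyclohexyl benzoate | OC[C@@]1(O)C(C)(C)CCC[C@@]1(C)OC(=O)c1ccccc1
F5 | step 6 | (1R,2R)-1-[(E)-2-iodoethenyl]-2,6,6-trimethyl-1,2-bis(trimethylsilyloxy)cyclohexane | I/C=C/[C@@]1(O[Si](C)(C)C)C(C)(C)CCC[C@@]1(C)O[Si](C)(C)C
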